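The ratio of target to side product in the ochre flask read 0.849 at 10.0 s and 0.845 at 120 s, so it held steady while the starting material fell from 21.9% to 0.1%.

| flask | starting material | coupling partner | free catalyst | remark | time |
|---|---|---|---|---|---|
| ochre | 0.018 M | 1.5 equiv | 0.5 mol% | the very flask that is asked about, followed so far |  |
| blue | 0.018 M | 1.5 equiv | 0.25 mol% | run made earlier |  |
| flask | 0.018 M | 1.50 equiv | 0.5 mol% |  | 5.0 min |

ochre run (percent of the starting material charged)

| time / s | target / % | side product / % | starting material / % |
|---|---|---|---|
| 10.0 | 27.6 | 32.5 | 21.9 |
| 30.0 | 42.2 | 49.7 | 3.1 |
| 60.0 | 45.6 | 52.9 | 0.7 |
| 80.0 | 45.6 | 54.0 | 0.3 |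
| 120 | 45.7 | 54.1 | 0.1 |

blue run (percent of the starting material charged)

| time / min | target / % | side product / % | starting material / % |
|---|---|---|---|
| 0.250 | 16.3 | 39.5 | 24.2 |
| 0.500 | 23.8 | 56.1 | 9.2 |
| 1.00 | 28.2 | 66.7 | 2.0 |
| 2.00 | 29.8 | 69.6 | 0.5 |
| 4.00 | 30.1 | 70.2 | 0.8 |

(readings scatter by 0.3 percentage points)

* at 5.0 min, what has stopped the reaction, if anything has (forward and back rates have come level / no working catalyst is left / all of the starting material has reacted / it is still moving / the coupling partner has run out first)
* how much target there is at 5.0 min, in percent of the starting material charged
* how much side product there is at 5.0 min, in percent of the starting material charged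
* amount of target if the flask were left three thousand times as long, in percent of the starting material charged

- the numbers in the tables scatter with a standard deviation of 0.3 percentage points
- steps thought possible: starting material + free catalyst <-> free catalyst + open intermediate; free catalyst + open intermediate <-> catalyst intermediate; coupling partner + catalyst intermediate -> free catalyst + target; starting material <-> dormant form; open intermediate -> side product
- the reaction counts as stopped when no species that holds the starting material changes by six tenths of a point or more over the second half of the time

Both products leave the open intermediate: the side product by a first-order step, the target by capture on free catalyst. I therefore divided the two rates and integrated the quotient with [free catalyst] constant, which gave [target]/[side product] proportional to [free catalyst]. The last ochre reading gave 9390 M⁻¹: this capture constant, a selectivity factor, is target over side product per [free catalyst] charged. The blue run, a separate flask with half the catalyst, read 9530 M⁻¹, close to it.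

The asked time is 2.50 times that of the last ochre reading, where starting material read 0.1%, so I took the whole charge as split between the two products. My reckoning put 45.8% into target and 54.2% into side product.

The forecast gave all of the starting material has reacted, with 45.9% target, 54.1% side product and 45.9% after the long wait: “Both exits are irreversible, so no equilibrium can hold material back”. My target share lay close to the forecast's.

    starting material + free catalyst ⇌ free catalyst + open intermediate (K = 1.00, k = 2800 M⁻¹ s⁻¹)
    free catalyst + open intermediate ⇌ catalyst intermediate (K = 250 M⁻¹, k = 1900 M⁻¹ s⁻¹)
    coupling partner + catalyst intermediate → free catalyst + target (k = 8300 M⁻¹ s⁻¹)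
    starting material ⇌ dormant form (K = 0.350, k = 0.0250 s⁻¹)
    open intermediate → side product (k = 0.190 s⁻¹)

The simulation gave all of the starting material has reacted, with 45.9% target, 54.1% side product and 45.9% after the long wait, so the capture constant came out at 9410 M⁻¹ for this flask. The forecast's split belonged to this [free catalyst]: side product had moved by 5 points at 0.41 mol% and at 0.61 mol%. For the neighbouring flask with 2 mol% of free catalyst, the capture constant gave a ratio of 3.38, hence a target share of 77.2%. That flask held 23.1% side product and 76.9% target at 5.00 min.

The numbers in the tables are calculated with constants of no real substance; the scatter is artificial.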